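## Structural features

The target 19 is a sesquiterpene coumarin: a trans-fused decalin of the ent-drimane series (rings A and B) whose C11 methylene is joined through an aryl ether oxygen to C7 of a coumarin. Drimane numbering is used throughout (C11 is the OCH2 carbon), and "syn" and "anti" give the face of the bicycle relative to the angular C10 methyl. Ring A carries the C4 gem-dimethyl group and a vicinal diol at C2 and C3. Ring B carries the trisubstituted C7=C8 alkene with its methyl and the C9 side chain. There are five stereocentres: C2 and C3 stand next to each other, and C5, C10 (quaternary) and C9 are contiguous around the ring fusion. In the chair–chair decalin both hydroxyls are equatorial (O2 anti, O3 syn), H5 is anti, and C11 is equatorial and syn. The absolute configuration is (2S,3S,5S,9R,10R).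

The fragile points are the coumarin lactone (hydroxide, strong nucleophiles, excess hydride), the C7=C8 alkene (acid can move it to C8=C9), and the homoallylic C11 oxygen (elimination toward C9). The real difficulty is the quaternary C10 in one absolute sense and the relay of its configuration to C5, C9, C2 and C3. The trans-diequatorial diol beside the gem-dimethyl group is the hardest part of that relay, because no single alkene oxidation delivers it.

The key step uses the fact that the C8(CH3)–C9(O)–C10(CH3) edge of ring B, with a removable oxygen at C6, is the substitution pattern of 2,6-dimethyl-1,4-benzoquinone. C1–C4 of ring A, gem-dimethyl included, is 4-methylpenta-1,3-diene, so ring A can close across C5=C10 by a [4+2] addition.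

## Logic of the disconnections

**19 back to 16 (through 18 and 17).** No skeletal bond is cut, only O2–Si and the C3–H bond. Syn-dihydroxylation gives a cis diol and epoxide opening gives the trans-diaxial diol, so the trans-diequatorial diol is traced to the C3 epimer and corrected through the C3 ketone. The gain is that every stereocentre except C3 is already that of 16. The demand is that O2 is told apart from O3 beforehand, and that hydride reaches C3 along the axial line without harming the lactone.

**16 to 14 and 15.** The C11–O(aryl) bond is cut. This keeps the base- and hydride-sensitive heteroaromatic lactone out of all carbanion, borane and samarium steps and makes the end convergent. The demand is substitution at a β-branched primary carbon without elimination toward C9, and selectivity over the C3 hydroxyl.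

**14 to 12 to 10.** The C11–O and C9–H bonds are removed (retro-hydroboration), then C9=C11 (retro-olefination). C9 returns to a carbonyl, the oxidation level the cycloaddition supplies, and the C9 stereocentre and one carbon disappear. The demand is addition of a carbanion to a carbonyl flanked by quaternary C10 and the methylated C8, and a borane that picks the exocyclic terminus and the face anti to the C10 methyl.

**10 to 9 to 8.** O2–Si is removed, then C2–O and C3–O. The isolated C2=C3 alkene is exactly what the diene leaves in ring A, so two stereocentres vanish. The demand is an oxidant that prefers the isolated alkene to the enone alkene and attacks anti to the C10 methyl, and a silylation that prefers equatorial O2.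

**8 to 6 to 5 to 4.** The C6 oxygen is put back. The C6 carbonyl is needed earlier to activate the dienophile and to make C5 epimerizable; after that it is redundant. The demand is a hydride that distinguishes the two carbonyls, and a reductive removal that returns the alkene to C7=C8 and leaves C2=C3 alone.

**4 to 3.** Only the C5–H bond changes. The cycloaddition is suprafacial and can give only the cis fusion, so the trans fusion must come from enolization toward C5. The demand is an equilibrium that lies on the trans side; no other stereocentre is enolizable.

**3 to 1 and 2.** The C1–C10 and C4–C5 bonds are cut, opening ring A. This gives two achiral commercial compounds that hold all fourteen carbons of the bicyclic core. The demand is regiocontrol (CH2 terminus to C10), formation of a quaternary centre with a sluggish diene, and control of the enantioface by a catalyst.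

## Other disconnections considered

**Alternative 1:** The cut goes through C5–C10 and C8–C9 and opens both rings to the acyclic triene A2, whose C3/C4 unit with the gem-dimethyl group would come from (S)-pantolactone A3. In the forward step, heating A2 lets the 7-silyloxy diene (C5=C6–C7=C8) add to the tethered (E)-enoate (C9=C10) to give the decalin A1.

- In its favour: both rings and four stereocentres (C5, C8, C9, C10) arise in one uncatalysed step. The 2,3-diol enters with its final trans relationship, so no inversion at C3 is needed. The absolute configuration rests on the chiral pool and not on a catalyst. On these three points it is the equal or the better of the chosen plan.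
- Against it here: the dienophile is a β,β-disubstituted enoate that must create quaternary C10, so forcing temperatures are to be expected. The facial course is decided only by the tether with its trans-fused acetonide. A3 is the less common enantiomer. A2 needs a long linear assembly with a (Z)-silyl enol ether. A1 still has the wrong ring B functionality (oxygen at C7, saturated C8, ester at C9), so enol triflate formation toward C8, reduction and ester reduction must follow.
- Comparison: structurally the chosen plan starts with the ring B pattern almost in place and pays with the C6 deoxygenation and the C3 inversion. Mechanistically it uses one catalyst-controlled step and then substrate control on a rigid decalin, where the alternative stakes three centres on one thermal transition state. In step count the chosen plan should be clearly shorter.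

**Alternative 2:** The cut is C9–C10 (ring B); the C5–C6 bond of the cyclization substrate A5 would come from an sp2–sp3 Suzuki coupling. In the forward step FSO3H at low temperature protonates C5 of the tetrasubstituted C5=C10 bond, the C10 cation is captured by the (E)-C8=C9 alkene through C9, and loss of H7 gives A4.

- In its favour: it is convergent. Ring B emerges with the C7=C8 alkene, the C8 methyl and the C11 oxygen at their final oxidation levels, so neither a deoxygenation nor a one-carbon homologation is needed; on redox economy it is better than the chosen plan. The diol is already trans and is shielded as a carbonate, so there is no inversion, which is also better. Trans fusion and equatorial C11 follow from addition of the (E)-alkene through a chair, which is as dependable as the substrate control of the chosen plan.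
- Against it here: the sense of the three new centres relative to C2/C3 depends on which face of the planar C10 cation is attacked, and the only bias is the distant carbonate. The β-oxygen at C2 destabilizes that cation. The neighbouring quaternary C4 invites a methyl shift. The allylic acetate can ionize in the superacid. The position of the final alkene is settled only by proton loss. Both fragments must also be made, one of them enantioenriched with the trans diol.
- Comparison: after its key step only acetate cleavage, etherification and carbonate removal remain, but fragment synthesis adds steps, so the totals should be comparable. The chosen plan is the stronger on stereocontrol and the weaker on functional-group economy.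

**Alternative 3:** The cut is C4–C5 and C9–C10, opening both rings to the epoxy polyene A7, a silyloxy epoxide of the farnesyl ether of 15 that already carries the coumarin. In the forward step MeAlCl2 opens the epoxide at tertiary C4, the two trisubstituted alkenes add in turn, and loss of H7 gives A6, which is identical with 18 of the chosen route.

- In its favour: it is the most direct plan. All carbons and the ether are in place before cyclization, and the chair–chair transition state sets C5, C9 and C10 relative to the epoxide carbon C3. It places the C3 hydroxyl and the C2 silyloxy group equatorial, exactly as 19 requires, and leaves one deprotection. On step economy and on direct access to the trans-diequatorial diol it is better than the chosen plan.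
- Against it here: the C2 oxygen must be built into the polyene stereoselectively, which rules out the simplest C15 precursors. The silyloxy group beside the epoxide withdraws electron density and can chelate the aluminium reagent. The coumarin carbonyl and the allylic aryl ether also bind the Lewis acid, and the allylic C11–O bond can ionize. The C8 cation can be trapped by the arene or lose a proton in three directions. Cyclizations of this kind are prone to monocyclic and ether by-products, and here that risk falls on the most advanced intermediate.
- Comparison: the alternative is shorter and mechanistically elegant but concentrates the risk in one step. The chosen plan is longer, spreads the risk over steps whose selectivity can be predicted one by one, and brings in the coumarin only after all organometallic chemistry.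

Key step: step 1

Assumption: the (S)-configured catalyst is taken to give the (8aR) adduct, as the usual binding model for quinones predicts (contact of the α-C–H with the ring oxygen, dienophile stacked on one phenyl group); if the sense proved opposite, the equally available (R)-catalyst would be used.

Step 1
Reactants: 1 (2,6-dimethyl-1,4-benzoquinone); 2 (4-methylpenta-1,3-diene)
Product: 3 cis-enedione (4aS,8aR)-2,5,5,8a-tetramethyl-4a,5,8,8a-tetrahydronaphthalene-1,4-dione
Conditions: (S)-B-o-tolyl oxazaborolidine from (S)-α,α-diphenylprolinol activated by Tf2NH (20 mol %), 2 (5 equiv), CH2Cl2, −78 → −20 °C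
Reagents that add atoms: none
Why: The cationic boron Lewis acid binds the C6 carbonyl of 1 (the more basic and less hindered oxygen, flanked by two C–H carbons) at the lone pair syn to C5–H and so lowers the LUMO of the adjacent C5=C10 bond; 2 then adds in a concerted, asynchronous endo [4+2] cycloaddition whose leading bond joins the diene CH2 terminus to the β-carbon C10. The closest known reaction type is the oxazaborolidinium-catalysed enantioselective Diels–Alder reaction of methyl-substituted 1,4-benzoquinones with acyclic dienes. Ring A is closed by this intermolecular cycloaddition, which forms C1–C10 and C4–C5 as a six-membered ring in one operation. C10 is controlled by the catalyst, because the bound quinone lies over one phenyl group of the diphenylcarbinol unit and the diene can reach only the open face; C5 follows from suprafacial addition and is therefore syn to the angular methyl (corrected in step 2). Regioselectivity is required and is secured twice, since the unsubstituted diene terminus is both the more nucleophilic one and the only one small enough to bond to the methyl-bearing C10, which sends the dimethylated terminus to C5. The two C=C bonds of 1 are equivalent by symmetry, so site selectivity reduces to mono-addition, and the remaining C7=C8 bond of 3 is a more hindered and less electrophilic dienophile. The small s-cis population of 2 is offset by the excess of diene and the strong activation.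

Step 2
Reactants: 3 (cis-enedione)
Product: 4 trans-enedione (4aR,8aR)-2,5,5,8a-tetramethyl-4a,5,8,8a-tetrahydronaphthalene-1,4-dione
Conditions: DBU (0.3 equiv), CH2Cl2, argon, rt
Reagents that add atoms: none
Why: C5–H is the only α-hydrogen of the C6 ketone; reversible deprotonation and reprotonation (thermodynamic epimerization) should move the ring fusion to the trans-decalin, in which both ring A bonds are equatorial on ring B. C10 is quaternary and cannot change; recovered 3 is resubmitted.

Step 3
Reactants: 4 (trans-enedione)
Product: 5 hydroxy enone 6-hydroxy-11-nor-ent-drima-2,7-dien-9-one (10R; H5 anti; 6-OH syn)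
Conditions: NaBH4, CeCl3·7H2O, MeOH, −78 °C
Reagents that add atoms: none
Why: Luche reduction gives 1,2-addition at the C6 carbonyl, which is far more accessible than the C9 carbonyl flanked by quaternary C10 and the methylated C8. Hydride should enter anti to the angular methyl; the new centre is removed again in step 5.

Step 4
Reactants: 5 (hydroxy enone)
Product: 6 acetoxy enone 6-acetoxy-11-nor-ent-drima-2,7-dien-9-one
Conditions: Ac2O, DMAP, pyridine, CH2Cl2, rt → 40 °C
Reagents that add atoms: acetic anhydride, CC(=O)OC(C)=O
Why: DMAP-catalysed acylation turns the allylic hydroxyl, which is γ to the C9 carbonyl, into a leaving group for reductive cleavage. No other nucleophilic group is present.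

Step 5
Reactants: 6 (acetoxy enone)
Product: 8 dienone 11-nor-ent-drima-2,7-dien-9-one (10R; H5 anti), via deconjugated enone 7 (not isolated)
Conditions: SmI2 (2.2 equiv), THF–MeOH, −78 °C; then DBU, CH2Cl2, rt
Reagents that add atoms: none
Why: SmI2 reduces the enone with loss of the γ-acetate (reductive elimination of a γ-acyloxy enone) and protonation at C8 gives the β,γ-unsaturated ketone 7. DBU then moves the double bond back into conjugation at C7=C8 (base-mediated alkene isomerization). C5 is no longer α to a carbonyl and keeps its configuration.

Step 6
Reactants: 8 (dienone)
Product: 9 cis-diol 2,3-dihydroxy-11-nor-ent-drim-7-en-9-one (both hydroxyls anti; 2-OH equatorial; 3-OH axial)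
Conditions: OsO4 (cat.), NMO, acetone–H2O, rt
Reagents that add atoms: osmium tetroxide, O=[Os](=O)(=O)=O (transfers both oxygens and is regenerated); N-methylmorpholine N-oxide, C[N+]1([O-])CCOCC1; water, O
Why: Catalytic syn-dihydroxylation prefers the electron-rich isolated C2=C3 bond to the conjugated, electron-poor C7=C8 bond. Attack anti to the axial C10 methyl and the pseudoaxial C4 methyl puts both hydroxyls on the anti face, which sets C2 as in the target and leaves C3 to be inverted.

Step 7
Reactants: 9 (cis-diol)
Product: 10 silyl ether 2-O-tert-butyldimethylsilyl derivative of 9
Conditions: TBSCl, imidazole, DMF, 0 °C → rt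
Reagents that add atoms: tert-butyldimethylsilyl chloride, CC(C)(C)[Si](C)(C)Cl
Why: Silylation selects the equatorial C2 hydroxyl, because the axial C3 hydroxyl is neopentyl and 1,3-diaxial to H1 and H5.

Step 8
Reactants: 10 (silyl ether)
Product: 12 diene 2-O-TBS-ent-drima-7,9(11)-diene-2,3-diol (3-OH axial), via β-hydroxysilane 11 (not isolated)
Conditions: Me3SiCH2Li (4 equiv), THF, −78 → 0 °C; aqueous work-up; then KH, THF, 0 °C → rt
Reagents that add atoms: (trimethylsilyl)methyllithium, [Li]C[Si](C)(C)C
Why: Peterson olefination: the small, strongly nucleophilic silylmethyl carbanion adds to the hindered C9 carbonyl (one equivalent is spent on the C3 hydroxyl), and the potassium alkoxide of 11 loses silanolate by syn-elimination. C9 becomes sp2, so the facial course of the addition does not matter.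

Step 9
Reactants: 12 (diene)
Product: 14 diol 2-O-TBS-ent-drim-7-ene-2,3,11-triol (3-OH axial; C11 syn and equatorial), via primary alkylborane 13 (not isolated)
Conditions: 9-BBN (3 equiv), THF, 0 °C → rt; then NaOH, H2O2, 0 °C → rt
Reagents that add atoms: hydrogen peroxide, OO
Why: Hydroboration–oxidation: 9-BBN adds to the 1,1-disubstituted terminus of the diene with boron at C11 and delivers hydrogen to C9 from the face anti to the axial C10 methyl, which makes C11 equatorial and syn. The trisubstituted C7=C8 bond is too hindered to react, and the oxidation proceeds with retention.

Step 10
Reactants: 14 (diol); 15 (umbelliferone, 7-hydroxy-2H-chromen-2-one)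
Product: 16 coumarin ether 3-epimer of the 2-O-TBS ether of the target (3-OH axial)
Conditions: PPh3, DIAD, THF, 0 °C → rt
Reagents that add atoms: none
Why: Mitsunobu etherification: the primary C11 hydroxyl is activated as an oxyphosphonium ion and displaced by the phenoxide of 15. The axial neopentyl C3 hydroxyl is too hindered to be activated.

Step 11
Reactants: 16 (coumarin ether)
Product: 17 ketone 3-oxo-2-O-TBS coumarin ether
Conditions: Dess–Martin periodinane, pyridine, CH2Cl2, rt
Reagents that add atoms: none
Why: Dess–Martin oxidation converts the axial C3 carbinol into the ketone under buffered conditions that leave the silyl ether, the alkene and the coumarin untouched. The equatorial C2 substituent is the stable epimer and should not move.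

Step 12
Reactants: 17 (ketone)
Product: 18 silyl ether of the target (2-O-TBS; 3-OH equatorial and syn)
Conditions: NaBH4, MeOH–THF, 0 °C
Reagents that add atoms: none
Why: Hydride adds to the C3 carbonyl along the axial line on the face opposite the axial C4 methyl and the C10 methyl, which gives the equatorial alcohol (substrate-controlled ketone reduction, as with 4,4-dimethyl-3-oxo terpenoids). At 0 °C the ketone should react far faster than the coumarin lactone.

Step 13
Reactants: 18 (silyl ether of the target)
Product: 19 target 7-{[(1R,4aS,6S,7S,8aR)-6,7-dihydroxy-2,5,5,8a-tetramethyl-1,4,4a,5,6,7,8,8a-octahydronaphthalen-1-yl]methoxy}-2H-chromen-2-one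
Conditions: TBAF, THF, 0 °C → rt
Reagents that add atoms: none
Why: Fluoride cleaves the Si–O bond (desilylation). A silyl shift between O2 and O3 beforehand would be harmless, because the same diol results.

Compound list

1 | 2,6-dimethyl-1,4-benzoquinone | CC1=CC(=O)C=C(C)C1=O | starting material
2 | 4-methylpenta-1,3-diene | CC(C)=CC=C | starting material
3 | cis-enedione, (4aS,8aR)-2,5,5,8a-tetramethyl-4a,5,8,8a-tetrahydronaphthalene-1,4-dione (H5 syn to the C10 methyl) | CC1=CC(=O)[C@H]2C(C)(C)C=CC[C@@]2(C)C1=O | intermediate
4 | trans-enedione, (4aR,8aR)-2,5,5,8a-tetramethyl-4a,5,8,8a-tetrahydronaphthalene-1,4-dione (H5 anti) | CC1=CC(=O)[C@@H]2C(C)(C)C=CC[C@@]2(C)C1=O | intermediate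
5 | hydroxy enone, 6-hydroxy-11-nor-ent-drima-2,7-dien-9-one (10R; trans-fused; 6-OH syn) | CC1=C[C@H](O)[C@@H]2C(C)(C)C=CC[C@@]2(C)C1=O | intermediate
6 | acetoxy enone, 6-acetate of 5 | CC1=C[C@H](OC(C)=O)[C@@H]2C(C)(C)C=CC[C@@]2(C)C1=O | intermediate
7 | deconjugated enone, 11-nor-ent-drima-2,6-dien-9-one (C8 epimers) | CC1C=C[C@@H]2C(C)(C)C=CC[C@@]2(C)C1=O | intermediate
8 | dienone, 11-nor-ent-drima-2,7-dien-9-one (10R; trans-fused) | CC1=CC[C@@H]2C(C)(C)C=CC[C@@]2(C)C1=O | intermediate
9 | cis-diol, 2,3-dihydroxy-11-nor-ent-drim-7-en-9-one (both OH anti; 2-OH equatorial, 3-OH axial) | CC1=CC[C@@H]2C(C)(C)[C@@H](O)[C@@H](O)C[C@@]2(C)C1=O | intermediate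
10 | silyl ether, 2-O-TBS derivative of 9 | CC1=CC[C@@H]2C(C)(C)[C@@H](O)[C@@H](O[Si](C)(C)C(C)(C)C)C[C@@]2(C)C1=O | intermediate
11 | β-hydroxysilane, 9-hydroxy-9-(trimethylsilylmethyl) adduct of 10 (9-OH syn) | CC1=CC[C@@H]2C(C)(C)[C@@H](O)[C@@H](O[Si](C)(C)C(C)(C)C)C[C@@]2(C)[C@@]1(O)C[Si](C)(C)C | intermediate
12 | diene, 2-O-TBS-ent-drima-7,9(11)-diene-2,3-diol (3-OH axial) | CC1=CC[C@@H]2C(C)(C)[C@@H](O)[C@@H](O[Si](C)(C)C(C)(C)C)C[C@@]2(C)C1=C | intermediate
13 | primary alkylborane, 11-(9-borabicyclo[3.3.1]nonan-9-yl) adduct of 12 (C11 syn) | CC1=CC[C@@H]2C(C)(C)[C@@H](O)[C@@H](O[Si](C)(C)C(C)(C)C)C[C@@]2(C)[C@@H]1CB1C2CCCC1CCC2 | intermediate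
14 | diol, 2-O-TBS-ent-drim-7-ene-2,3,11-triol (3-OH axial; C11 syn, equatorial) | CC1=CC[C@@H]2C(C)(C)[C@@H](O)[C@@H](O[Si](C)(C)C(C)(C)C)C[C@@]2(C)[C@@H]1CO | intermediate
15 | umbelliferone, 7-hydroxy-2H-chromen-2-one | O=c1ccc2ccc(O)cc2o1 | starting material
16 | coumarin ether, 3-epimer of the 2-O-TBS ether of the target (3-OH axial) | CC1=CC[C@@H]2C(C)(C)[C@@H](O)[C@@H](O[Si](C)(C)C(C)(C)C)C[C@@]2(C)[C@@H]1COc1ccc2ccc(=O)oc2c1 | intermediate
17 | ketone, 3-oxo-2-O-TBS coumarin ether | CC1=CC[C@@H]2C(C)(C)C(=O)[C@@H](O[Si](C)(C)C(C)(C)C)C[C@@]2(C)[C@@H]1COc1ccc2ccc(=O)oc2c1 | intermediate
18 | silyl ether of the target (2-O-TBS; 3-OH equatorial) | CC1=CC[C@@H]2C(C)(C)[C@H](O)[C@@H](O[Si](C)(C)C(C)(C)C)C[C@@]2(C)[C@@H]1COc1ccc2ccc(=O)oc2c1 | intermediate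
19 | 7-{[(1R,4aS,6S,7S,8aR)-6,7-dihydroxy-2,5,5,8a-tetramethyl-1,4,4a,5,6,7,8,8a-octahydronaphthalen-1-yl]methoxy}-2H-chromen-2-one | CC1=CC[C@@H]2C(C)(C)[C@H](O)[C@@H](O)C[C@@]2(C)[C@@H]1COc1ccc2ccc(=O)oc2c1 | target

Total step count: 13. Longest linear sequence: 13 steps, from 1 and 2 to 19; 15 is commercial and enters at step 10.

Steps least certain to work

**Step 1 (key step).** The cycloaddition may be slow, because the (Z)-methyl of 2 disfavours the s-cis conformer and C10 becomes quaternary. Acid-induced oligomerization of the diene and an unselective background reaction could then erode conversion and enantioselectivity. The fallback uses an activated diene with the same carbon skeleton; it sets out from 1 and comes back at 3.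
- Commercial 4-methylpent-3-en-2-one is converted with LDA and TIPSOTf into the silyloxy diene 4-methyl-2-(triisopropylsilyloxy)penta-1,3-diene F1.
- Under the same catalyst F1 should add to 1 with the same orientation (CH2 terminus to C10) to give the cis-fused 2-silyloxy adduct F2.
- CsF and PhNTf2 convert F2 into the C2 enol triflate F3.
- Pd(OAc)2, PPh3, Bu3N and HCO2H reduce F3 to 3.

**Step 2.** The equilibration may stop short or lie on the wrong side, because in the trans isomer the C4 gem-dimethyl group presses on the C6 carbonyl oxygen and on the C10 methyl; air oxidation of the dienolate is a second hazard. The fallback replaces thermodynamic by kinetic control; it sets out from 3 and comes back at 4.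
- TMSOTf and Et3N convert 3 into the silyl dienol ether 6-(trimethylsilyloxy)-5,7-diene F4.
- Treatment with TBAF and AcOH in THF at −78 °C should protonate C5 from the face anti to the angular methyl and give 4.

**Step 4.** Acylation may be sluggish, because the C6 hydroxyl sits syn to both the C10 methyl and the axial C4 methyl; forcing conditions could cause elimination toward C5, and excess SmI2 in step 5 could over-reduce the enone. The fallback avoids the alcohol; it sets out from 4 and comes back at 8 through 7.
- p-Toluenesulfonyl hydrazide condenses with the accessible C6 carbonyl to give the tosylhydrazone F5.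
- Catecholborane followed by NaOAc·3H2O reduces it through an allylic diazene, which loses dinitrogen with transposition of the alkene to give 7.
- DBU isomerizes 7 to 8 as in step 5.

**Step 8.** The carbanion may fail to add to the carbonyl between quaternary C10 and the methylated C8, with γ-deprotonation at C6 instead, or the hindered alkoxide may eliminate incompletely. The fallback changes the mechanism from nucleophilic addition–elimination to a titanium carbene olefination; it sets out from 10 and comes back at 12.
- Cp2TiMe2 in toluene at 65 °C generates the titanocene methylidene, which methylenates the C9 carbonyl by [2+2] addition and cycloreversion under non-basic conditions.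
- The C3 hydroxyl is held as a titanium alkoxide and freed on work-up.
- The fallback makes no new compound (F0).

**Step 9.** Hydrogen delivery to C9 may show poor facial selectivity, the borane may attack the diene elsewhere, or the acid-sensitive diene may isomerize before it reacts. The fallback sets C9 under thermodynamic control and avoids the diene; it sets out from 10 and comes back at 14.
- Dimethylsulfonium methylide (Me3SI, KHMDS, THF) adds to the C9 carbonyl to give the spiro-epoxide F6.
- MgBr2·OEt2 rearranges F6 by a 1,2-hydride shift to the β,γ-unsaturated aldehyde F7. Brief exposure to DBU should settle it as the equatorial epimer, with the formyl group syn to the C10 methyl.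
- NaBH4 reduces F7 to 14.

**Step 10.** Displacement at the β-branched C11 may be slow, so that the activated oxygen is lost by elimination toward C9 or the reduced azodicarboxylate is alkylated instead. The fallback is a two-step Williamson etherification; it sets out from 14 and comes back at 16.
- MsCl and Et3N at 0 °C convert the primary hydroxyl selectively into the mesylate F8.
- 15 with Cs2CO3 in DMF at 60 °C displaces the mesylate to give 16.

Further compounds

F1 | step 1 | 4-methyl-2-(triisopropylsilyloxy)penta-1,3-diene | C=C(O[Si](C(C)C)(C(C)C)C(C)C)C=C(C)C
F2 | step 1 | cis-fused 2-(triisopropylsilyloxy) analogue of 3 (silyl enol ether at C2=C3) | CC1=CC(=O)[C@H]2C(C)(C)C=C(O[Si](C(C)C)(C(C)C)C(C)C)C[C@@]2(C)C1=O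
F3 | step 1 | C2 enol triflate of the cis-fused enedione | CC1=CC(=O)[C@H]2C(C)(C)C=C(OS(=O)(=O)C(F)(F)F)C[C@@]2(C)C1=O
F4 | step 2 | silyl dienol ether, 6-(trimethylsilyloxy)-11-nor-ent-drima-2,5,7-trien-9-one | CC1=CC(O[Si](C)(C)C)=C2C(C)(C)C=CC[C@@]2(C)C1=O
F5 | step 4 | C6 tosylhydrazone of 4 | CC1=CC(=NNS(=O)(=O)c2ccc(C)cc2)[C@@H]2C(C)(C)C=CC[C@@]2(C)C1=O
F0 | step 8 | none | none
F6 | step 9 | spiro-epoxide, 9,11-epoxide from 10 (epoxide oxygen syn) | CC1=CC[C@@H]2C(C)(C)[C@@H](O)[C@@H](O[Si](C)(C)C(C)(C)C)C[C@@]2(C)[C@@]13CO3
F7 | step 9 | aldehyde, 2-O-TBS-3-hydroxy-ent-drim-7-en-11-al (formyl group syn, equatorial) | CC1=CC[C@@H]2C(C)(C)[C@@H](O)[C@@H](O[Si](C)(C)C(C)(C)C)C[C@@]2(C)[C@@H]1C=O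
F8 | step 10 | C11 mesylate of 14 | CC1=CC[C@@H]2C(C)(C)[C@@H](O)[C@@H](O[Si](C)(C)C(C)(C)C)C[C@@]2(C)[C@@H]1COS(C)(=O)=O
A1 | alternative 1 | trans-decalin silyl enol ether methyl ester with the 2,3-acetonide | C[C@@H]1C(O[Si](C)(C)C(C)(C)C)=C[C@@H]2C(C)(C)[C@@H]3OC(C)(C)O[C@H]3C[C@@]2(C)[C@@H]1C(=O)OC
A2 | alternative 1 | acyclic triene: (Z)-silyloxy diene tethered through the trans-acetonide to the (E)-enoate | C/C=C(O[Si](C)(C)C(C)(C)C)/C=C/C(C)(C)[C@@H]1OC(C)(C)O[C@H]1C/C(C)=C/C(=O)OC
A3 | alternative 1 | (S)-pantolactone | O=C1OCC(C)(C)[C@@H]1O
A4 | alternative 2 | 2,3-carbonate 11-acetate of the ent-drim-7-ene triol | CC1=CC[C@@H]2C(C)(C)[C@@H]3OC(=O)O[C@H]3C[C@@]2(C)[C@@H]1COC(C)=O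
A5 | alternative 2 | monocyclic cyclization substrate: ring A cyclohexene carbonate with the (E)-acetoxy side chain at C5 | CC1=C(CC/C(C)=C/COC(C)=O)C(C)(C)[C@@H]2OC(=O)O[C@H]2C1
A6 | alternative 3 | 2-O-tert-butyldimethylsilyl ether of the target | CC1=CC[C@@H]2C(C)(C)[C@H](O)[C@@H](O[Si](C)(C)C(C)(C)C)C[C@@]2(C)[C@@H]1COc1ccc2ccc(=O)oc2c1
A7 | alternative 3 | silyloxy epoxy farnesyl ether of umbelliferone (epoxide at C3–C4, silyloxy group at C2) | CC1(C)O[C@@H]1[C@@H](O[Si](C)(C)C(C)(C)C)C/C(C)=C/CC/C(C)=C/COc1ccc2ccc(=O)oc2c1
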